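## Analysis of the target

Compound 38 is a linear octamer of oxygenated benzene rings, lettered here A to H from the 2,4,6-trihydroxyphenyl end to the 3,4,5-trihydroxyphenoxy end. Ring atoms are numbered from the carbon that carries the ether oxygen pointing towards ring A (B1, C1 … H1); in ring A the ether carbon is A2. Seven diaryl ether bonds hold the chain together: A2–O–B1, B5–O–C1, C2–O–D1, D4–O–E1, E2–O–F1, F4–O–G1 and G2–O–H1. Rings A, B, D, F and H carry four oxygens, rings C, E and G five; there are 21 free phenolic hydroxyls, no ring-to-ring C–C bond and no stereocentre, so nothing has to be set or preserved stereochemically. The free polyphenol is acidic and easily oxidised in air, most of all at the three-hydroxyl arrays of rings C, E, G and H, so every hydroxyl has to stay masked until the last step. The difficulty lies in the ether bonds: all rings are electron-rich, which excludes ordinary nucleophilic aromatic substitution, and A2, C2, D4, E2, F4 and G2 each sit between two ortho oxygens. Rings B, D and F look alike but differ: in D and F the two ether oxygens are para, in ring B they are meta, with B1 isolated between the CH carbons B2 and B6 and B5 next to the hydroxyl carbons B4 and B3. This 1-hydroxy-3-aryloxy-4,5-dialkoxy arrangement is what a dialkoxy vinylketene and an aryloxyalkyne give in a benzannulation, and the route rests on it: ring B is built on the C1 oxygen of ring C instead of being coupled to it.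

## Retrosynthetic reasoning

**38 ⇐ 37.** The last operation can only be the unmasking of the hydroxyls. All 21 are carried as methyl ethers, which survive organolithium reagents, copper and palladium catalysis and heating to 110 °C. The forward step is one exhaustive Lewis-acid ether cleavage; the diaryl ether bonds are safe because the halide that removes methyl groups cannot attack an aryl carbon.

**37 ⇐ 27 + 36.** The cut at C2–O–D1 divides the eight rings into three (phenol 27) and five (bromide 36). It follows a rule used for every coupling in the route: the oxygen flanked by two ortho oxygens stays on the nucleophile, and the carbon with only CH neighbours becomes the electrophile. Copper-mediated arylation accepts a crowded phenoxide far better than a crowded, electron-rich aryl halide. The forward reaction has to join two large electron-rich partners, so it is placed late.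

**27 ⇐ 26.** The C2 hydroxyl must be distinguishable from all others up to this point. In 26 it is a benzyl ether, the only orthogonal group of the route, removed by hydrogenolysis at a stage where no halogen is present.

**26 ⇐ 24 + 25, and 24 ⇐ 23.** A2–O–B1 is cut with the same polarity: ring A arrives complete as the crowded phenol 25, and B1 becomes the electrophile as the triflate 24. 24 is the sulfonate of 23, so the free hydroxyl that the ring-forming step leaves at B1 is used directly as the handle for ring A. Building ring A carbon by carbon on the B1 oxygen was weighed and not followed, because its closing C-acylation would compete with O-acylation of the same enolate chain.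

**23 ⇐ 14 + 18 (key disconnection).** Three bonds of ring B are cut: B1–B6, B4–B5 and B1–B2. Ring B falls into a four-carbon unit, the cyclobutenone 18 (B1, B4, B3, B2, with the methoxyls already on B4 and B3), and a two-carbon unit, the alkyne of the ynol ether 14 (B6 and B5, the latter already bound to the ring C oxygen). The gain is that B5–O–C1 is never made on an aromatic carbon: it is an alkynyl ether in 14 and becomes a diaryl ether as ring B forms around it. The four oxygens of ring B come out differentiated: free hydroxyl at B1, ether at B5, methoxyls at B3 and B4. The forward reaction has to generate a vinylketene from 18, add it to 14 in the right orientation and aromatise, under neutral thermal conditions.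

**14 ⇐ 11 ⇐ 8 + 9.** 14 is cut at the O–C(sp) bond. 9 supplies both alkyne carbons: the phenoxide of 8 adds to dichloroacetylene 10 released from 9, giving the dichlorovinyl ether 11, and an alkyllithium then removes both chlorines. The benzyl ether and methoxyls of ring C are inert to both operations.

**8 ⇐ 6 ⇐ 5 ⇐ 3 ⇐ 1.** The C1 hydroxyl of 8 stands where an aldehyde can be placed. 8 is traced back through aryl formate cleavage to the aldehyde 6, by O-benzylation to the salicylaldehyde 5, and by ortho-formylation to 3, which has one free ortho position. 3 is the oxidation product of commercial 1. The order formylation, benzylation, oxidation decides without selective protection which of the two neighbouring oxygens is the benzyl ether (C2) and which is the free phenol (C1).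

**18 ⇐ 17 ⇐ 16 ⇐ 15.** 18 has the skeleton and both methoxyls of 15; one carbonyl has become a methylene. The disconnection is a deoxygenation, back through the acetate 17 and the alcohol 16 to 15. The forward problem is to remove the C4 oxygen without moving the double bond. A two-electron reduction of the α-acyloxy ketone with protonation at the α-carbon is chosen, because an ionising method would pass through a cation best stabilised, and therefore quenched, at the methoxy-bearing carbon C2.

**36 ⇐ 35 + 31.** The pentamer is assembled from the ring H end so that the D1 bromide arrives last. D4–O–E1 is cut into the iodide 35 and the bromophenol 31: the oxygen between two methoxyls stays on the phenol, and E1, with one ortho substituent, is the electrophile. The coupling must consume the iodide of 35 and leave the bromide of 31, which is why the two ring types carry different halogens.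

**35 ⇐ 28 + 34, and 34 ⇐ 32.** E2–O–F1 is cut into the iodophenol 28 and the boronic acid 34. The nucleophile itself carries the iodide needed for the next coupling, so a halide-consuming reaction is excluded; an oxidative copper coupling with an arylboronic acid leaves aryl iodides alone. 34 comes from the bromide 32 by halogen–lithium exchange and borylation.

**32 ⇐ 30 + 31, and 30 ⇐ 28 + 29.** The same two disconnections are repeated one ring pair further out: F4–O–G1 gives the iodide 30 and again 31; G2–O–H1 gives 28 and the commercial boronic acid 29. Rings C, E and G thus derive from one phenol (3), rings D and F from one bromophenol (31).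

**28 ⇐ 3.** 28 is the iodination product of 3, already available from the ring C series; the para position and one ortho position are blocked, so only C6 can react.

## Alternatives that were turned down

**Alternative 1:** Ring C as an electrophilic hub.
- Disconnection: both ether bonds of ring C, B5–O–C1 and C2–O–D1, are cut in one operation, with ring C as electrophile and its neighbours as phenoxides.
- Forward key step: the cationic CpRu η6-arene complex A2 of ring C, with chlorides at C1 and C2, takes up the rings A–B phenoxide at C1 and then a ring D phenoxide at C2 in one flask. The product is complex A1, the CpRu hexafluorophosphate complex of the deca-O-methyl rings A–B–C–D tetramer with a benzyl ether at D4; the metal is removed later by photolysis.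
- For it: two of the seven ether bonds, including the doubly flanked C2 ether, form in one flask near room temperature. Activation of chloroarenes by cationic ruthenium for diaryl ether formation is well established. The plan is more convergent than the chosen one.
- Against it: the two chlorides of A2 differ only in their neighbours (CH beside C1, methoxyl beside C2). The first phenoxide must choose C1 on a small steric difference, and attack at C2 would give a constitutional isomer with rings B and D exchanged that would be hard to separate. The second substitution occurs at the more hindered carbon of a ring that has become more electron-rich. Ruthenium is stoichiometric. The rings A–B phenol, with its 1,3,4,5-oxygen pattern and its A2–O–B1 bond, still has to be made by other means.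
- Comparison: Alternative 1 is stronger in convergence and in bonds formed per operation. The chosen route offers a regiochemistry that follows from the mechanism of a cycloaddition instead of a competition between two similar leaving groups, needs no stoichiometric transition metal, and creates ring B with its oxygens differentiated.

**Alternative 2:** Ring A from an aryloxy triketide.
- Disconnection: ring A is opened at A1–A2, so its six carbons become a 3,5-dioxohexanoate chain whose C6 carries the B1 oxygen.
- Forward key step: a strong amide base converts the keto ester A4 into its trianion, C6 attacks the ester carbon, and the cyclic trione tautomerises to the triol A3, which keeps a bromide at B5 for later coupling to ring C.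
- For it: A2–O–B1 is made by O-alkylation of a phenol and never by arylation. The chain is short to prepare and no metal is involved. Up to A3 the step count is equal to or better than anything in the chosen route.
- Against it: the C6 carbanion must attack an ester that is at that moment part of a β-keto ester enolate, a poor electrophile, through a tetrahedral intermediate carrying four negative charges. The usual reaction of 3,5-dioxo esters with base is O-acylation to a 4-hydroxypyranone, and retro-Claisen cleavage is a further escape. The aryl bromide must survive the base. The ring that is built is the one whose ether can be made by a well-matched coupling (crowded oxygen on phenol 25, unhindered B1 on the electrophile, as in steps 11 and 12), while B5–O–C1, with an ortho substituent on each partner, is left to copper. A3 also needs three methylations before it can be used.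
- Comparison: the chosen route offers a ring closure with a close thermal precedent under neutral conditions, and spends its ring construction on B5–O–C1 instead of A2–O–B1.

**Alternative 3:** Ring G by cyclobutenone ring expansion.
- Disconnection: ring G is opened at G1–G6 to a dienylketene and further back to the four-membered ring of the cyclobutenone A6, which already carries the ring H oxygen and three methoxyls.
- Forward key step: heating A6 in a high-boiling aromatic solvent opens the four-membered ring, 6π electrocyclisation closes ring G, and tautomerisation gives the phenol A5.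
- For it: thermal ring expansion of 4-alkenyl-4-alkoxycyclobutenones to highly oxygenated phenols is better precedented than the key step chosen here. All five oxygens of ring G are set at once, A6 derives from a squarate such as 15, and G2–O–H1 arises by simple addition–elimination on the squarate. On precedent for the ring-forming step Alternative 3 is the stronger plan.
- Against it: the bond it avoids, G2–O–H1, is the easiest ether type in the molecule (crowded phenol, unhindered arylboronic acid; one step, step 15), so a single coupling is replaced by a linear sequence of about four steps. A5 emerges with its free hydroxyl at G1, beside the bulky aryloxy group. To reach ring F this hydroxyl would have to attack a carbon between two methoxyls, or become a sulfonate attacked by a phenol with two ortho methoxyls; either way it is the most congested bond in the molecule with poor polarity. Addition of the alkenyl nucleophile to a squarate with two different oxygen substituents must also distinguish two carbonyls.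
- Comparison: the chosen key step is less well precedented. In exchange its free hydroxyl appears at B1 between two CH carbons, where it becomes an unhindered electrophile for ring A, and it joins two fragments of similar size convergently.

Key step: step 10

Assumption: 38 is taken as the achiral constitution drawn, with free rotation about all seven ether bonds, so no atropisomerism has to be controlled.

## Route

Step 1
Reactants: 1 2,3,4-trimethoxybenzaldehyde
Product: 3 2,3,4-trimethoxyphenol, via 2,3,4-trimethoxyphenyl formate 2 (not isolated)
Conditions: mCPBA, CH2Cl2, 0 °C to rt; then K2CO3, MeOH, rt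
Reagents that add atoms: mCPBA (3-chloroperoxybenzoic acid), O=C(OO)c1cccc(Cl)c1
Why: Baeyer–Villiger oxidation of an electron-rich benzaldehyde (Dakin-type); the aryl group, activated by ortho and para methoxyls, migrates in preference to hydride, and the formate 2 is methanolysed to the phenol.

Step 2
Reactants: 3 2,3,4-trimethoxyphenol
Product: 5 2-hydroxy-3,4,5-trimethoxybenzaldehyde, via 6-(hydroxymethyl)-2,3,4-trimethoxyphenol 4 (not isolated)
Conditions: MgCl2, Et3N, (CH2O)n, MeCN, reflux; aq. HCl work-up
Reagents that add atoms: formaldehyde (from paraformaldehyde), C=O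
Why: Magnesium-mediated ortho-formylation of a phenol (Casnati–Skattebøl); the magnesium phenoxide delivers formaldehyde to C6, the only free ortho position, and a second formaldehyde oxidises the benzylic alkoxide of 4 by hydride transfer.

Step 3
Reactants: 5 2-hydroxy-3,4,5-trimethoxybenzaldehyde
Product: 6 2-(benzyloxy)-3,4,5-trimethoxybenzaldehyde
Conditions: BnBr, K2CO3, DMF, rt to 50 °C
Reagents that add atoms: benzyl bromide, BrCc1ccccc1
Why: Williamson ether synthesis on the only acidic group; benzylating at this stage marks the future C2 oxygen of ring C as the one orthogonal position.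

Step 4
Reactants: 6 2-(benzyloxy)-3,4,5-trimethoxybenzaldehyde
Product: 8 2-(benzyloxy)-3,4,5-trimethoxyphenol, via 2-(benzyloxy)-3,4,5-trimethoxyphenyl formate 7 (not isolated)
Conditions: mCPBA, CH2Cl2, 0 °C to rt; then K2CO3, MeOH, rt
Reagents that add atoms: mCPBA (3-chloroperoxybenzoic acid), O=C(OO)c1cccc(Cl)c1
Why: Baeyer–Villiger oxidation; the aryl ring with its ortho benzyloxy and para methoxy groups migrates, the formate 7 is cleaved by methanol, and the benzyl ether is inert to peracid and carbonate.

Step 5
Reactants: 8 2-(benzyloxy)-3,4,5-trimethoxyphenol; 9 trichloroethylene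
Product: 11 2-(benzyloxy)-1-{[(E)-1,2-dichloroethenyl]oxy}-3,4,5-trimethoxybenzene, via dichloroacetylene 10 (not isolated)
Conditions: K2CO3, DMF, 70 °C
Reagents that add atoms: none
Why: Standard preparation of aryl 1,2-dichlorovinyl ethers: base eliminates HCl from 9 to give dichloroacetylene 10 in low concentration, and the phenoxide adds to it in anti fashion; this sets the E geometry, which has no bearing on the next step.

Step 6
Reactants: 11 2-(benzyloxy)-1-{[(E)-1,2-dichloroethenyl]oxy}-3,4,5-trimethoxybenzene
Product: 14 2-(benzyloxy)-1-(ethynyloxy)-3,4,5-trimethoxybenzene (ring C ynol ether), via chloroethynyl ether 12 (not isolated), via lithium aryloxyacetylide 13 (not isolated)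
Conditions: n-BuLi (2.3 equiv), THF, −78 to −40 °C; then MeOH, −78 °C
Reagents that add atoms: none
Why: Known conversion of 1,2-dichlorovinyl ethers into ynol ethers: deprotonation and β-elimination give the chloroalkyne 12, chlorine–lithium exchange gives the acetylide 13, and protonation gives the terminal ynol ether, which is purified quickly on base-washed silica and used at once. The low temperature keeps the benzyl ether from being metalated.

Step 7
Reactants: 15 dimethyl squarate (3,4-dimethoxycyclobut-3-ene-1,2-dione)
Product: 16 rac-4-hydroxy-2,3-dimethoxycyclobut-2-en-1-one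
Conditions: LiAlH(OtBu)3, THF, −78 °C
Reagents that add atoms: none
Why: 1,2-Reduction of one of two equivalent carbonyls by a bulky alkoxyaluminium hydride, a known monoreduction of squarate esters; the alkoxide formed deactivates the second carbonyl, and the new stereocentre is racemic and is removed in step 9.

Step 8
Reactants: 16 rac-4-hydroxy-2,3-dimethoxycyclobut-2-en-1-one
Product: 17 rac-2,3-dimethoxy-4-oxocyclobut-2-en-1-yl acetate
Conditions: Ac2O, pyridine, DMAP (cat.), CH2Cl2, 0 °C
Reagents that add atoms: acetic anhydride, CC(=O)OC(C)=O
Why: DMAP-catalysed acylation of the secondary α-hydroxy ketone turns the C4 oxygen into a leaving group for the reduction; basic conditions avoid the acid-promoted allylic transposition of this alcohol.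

Step 9
Reactants: 17 rac-2,3-dimethoxy-4-oxocyclobut-2-en-1-yl acetate
Product: 18 2,3-dimethoxycyclobut-2-en-1-one
Conditions: SmI2 (2.2 equiv), THF–MeOH, −78 °C
Reagents that add atoms: none
Why: SmI2 reduction of an α-acyloxy ketone, a known reaction type: electron transfer to the carbonyl expels acetate, and methanol protonates the resulting enolate at the α-carbon C4, the usual kinetic site, so the tetrasubstituted C2=C3 double bond with both methoxyls stays conjugated with the carbonyl. The vinylic C2–OMe bond lies in the plane of the π system and is not cleaved.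

Step 10
Reactants: 14 2-(benzyloxy)-1-(ethynyloxy)-3,4,5-trimethoxybenzene; 18 2,3-dimethoxycyclobut-2-en-1-one
Product: 23 5-[2-(benzyloxy)-3,4,5-trimethoxyphenoxy]-3,4-dimethoxyphenol (rings B–C phenol), via vinylketene 19 (not isolated), via vinylcyclobutenone adduct 20 (not isolated), via dienylketene 21 (not isolated), via cyclohexadienone 22 (not isolated)
Conditions: 18 (1.5 equiv), PhMe, sealed tube, 80 °C then 110 °C; then K2CO3, MeOH, rt
Reagents that add atoms: none
Why: Proposed new method: on heating, 18 should undergo 4π electrocyclic ring opening to the vinylketene 19, whose ketene C=C adds to the ynol ether 14 in a (2+2) cycloaddition to give the 4-vinylcyclobutenone 20; a second 4π opening gives the dienylketene 21, which closes ring B by a thermal disrotatory 6π electrocyclisation (B1–B2 bond) to the cyclohexadienone 22, and enolisation gives the phenol 23. The closest known reaction type is the Danheiser benzannulation of cyclobutenones with alkoxyalkynes to 3-alkoxyphenols; new here are the aryl ethynyl ether as ketenophile and the 2,3-dialkoxy substitution of the cyclobutenone. The step needs the regiochemistry of the (2+2) addition, and the polarity of 14 secures it: the oxygen makes the terminal CH carbon nucleophilic, so it bonds to the ketene carbonyl carbon (B1–B6), and the aryloxy carbon bonds to the methoxy-bearing ketene carbon (B4–B5), placing the ring C oxygen at B5 beside the B4 methoxyl. In the opening of 20 the methoxy group on the quaternary carbon should rotate outward and the methoxyvinyl group inward, which gives the Z dienylketene that can cyclise. No stereocentre is formed, and aromatisation makes the sequence irreversible. An aryl ynol ether lacks the retro-ene fragmentation open to alkyl ynol ethers, which should help it survive the temperature, and the electron-rich ring C keeps the alkyne nucleophilic. The carbonate treatment only frees any product phenol that has been acylated by 19.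

Step 11
Reactants: 23 5-[2-(benzyloxy)-3,4,5-trimethoxyphenoxy]-3,4-dimethoxyphenol
Product: 24 5-[2-(benzyloxy)-3,4,5-trimethoxyphenoxy]-3,4-dimethoxyphenyl trifluoromethanesulfonate
Conditions: Tf2O, pyridine, CH2Cl2, 0 °C
Reagents that add atoms: trifluoromethanesulfonic anhydride, O=S(=O)(OS(=O)(=O)C(F)(F)F)C(F)(F)F
Why: O-Sulfonylation of the phenol; B1 lies between two CH carbons, so the triflate is an unhindered electrophile for the next step.

Step 12
Reactants: 24 5-[2-(benzyloxy)-3,4,5-trimethoxyphenoxy]-3,4-dimethoxyphenyl trifluoromethanesulfonate; 25 2,4,6-trimethoxyphenol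
Product: 26 2-{5-[2-(benzyloxy)-3,4,5-trimethoxyphenoxy]-3,4-dimethoxyphenoxy}-1,3,5-trimethoxybenzene (rings A–B–C benzyl ether)
Conditions: Pd(OAc)2 (cat.), t-BuXPhos (2-di-tert-butylphosphino-2′,4′,6′-triisopropylbiphenyl), K3PO4, PhMe, 100 °C, argon
Reagents that add atoms: none
Why: Palladium-catalysed C–O cross-coupling of an aryl triflate with a phenol (Buchwald–Hartwig etherification): zerovalent palladium inserts into the unhindered B1–OTf bond and the bulky biarylphosphine promotes C–O reductive elimination. The crowded partner is the phenoxide, which this coupling tolerates, and the benzyl ether is inert.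

Step 13
Reactants: 26 2-{5-[2-(benzyloxy)-3,4,5-trimethoxyphenoxy]-3,4-dimethoxyphenoxy}-1,3,5-trimethoxybenzene
Product: 27 6-[2,3-dimethoxy-5-(2,4,6-trimethoxyphenoxy)phenoxy]-2,3,4-trimethoxyphenol (rings A–B–C phenol, free hydroxyl at C2)
Conditions: H2 (1 atm), Pd/C, EtOAc–MeOH, rt
Reagents that add atoms: none
Why: Hydrogenolysis of the benzyl aryl ether; the molecule holds no halogen or other reducible group, and methyl and diaryl ethers are untouched.

Step 14
Reactants: 3 2,3,4-trimethoxyphenol
Product: 28 6-iodo-2,3,4-trimethoxyphenol
Conditions: I2, NaHCO3, THF–H2O, 0 °C to rt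
Reagents that add atoms: iodine, II
Why: Electrophilic iodination through the phenoxide; the para position and one ortho position carry methoxyls, so C6 is the only site activated by the phenoxide oxygen.

Step 15
Reactants: 28 6-iodo-2,3,4-trimethoxyphenol; 29 (3,4,5-trimethoxyphenyl)boronic acid
Product: 30 1-iodo-3,4,5-trimethoxy-2-(3,4,5-trimethoxyphenoxy)benzene (rings G–H iodide)
Conditions: Cu(OAc)2, pyridine, 4 Å MS, CH2Cl2, air, rt
Reagents that add atoms: none
Why: Chan–Lam coupling; oxidative copper-mediated O-arylation with an unhindered arylboronic acid is known to accept phenols with two ortho substituents, ortho-iodophenols included, and at room temperature without a low-valent metal the carbon–iodine bond is kept.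

Step 16
Reactants: 30 1-iodo-3,4,5-trimethoxy-2-(3,4,5-trimethoxyphenoxy)benzene; 31 4-bromo-2,6-dimethoxyphenol
Product: 32 5-bromo-1,3-dimethoxy-2-[3,4,5-trimethoxy-2-(3,4,5-trimethoxyphenoxy)phenoxy]benzene (rings F–G–H bromide)
Conditions: CuI (cat.), picolinic acid, K3PO4, DMSO, 80 °C, argon
Reagents that add atoms: none
Why: Ligand-accelerated Ullmann diaryl ether synthesis, known for hindered phenols with ortho-substituted aryl iodides. The iodide of 30 should react with monovalent copper much faster than the bromide of 31, which as a para-bromophenoxide is strongly deactivated; 30 is used in slight excess so that little phenoxide is left for the product bromide.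

Step 17
Reactants: 32 5-bromo-1,3-dimethoxy-2-[3,4,5-trimethoxy-2-(3,4,5-trimethoxyphenoxy)phenoxy]benzene
Product: 34 {3,5-dimethoxy-4-[3,4,5-trimethoxy-2-(3,4,5-trimethoxyphenoxy)phenoxy]phenyl}boronic acid (rings F–G–H boronic acid), via aryllithium 33 (not isolated)
Conditions: n-BuLi, THF, −78 °C; B(OiPr)3, −78 °C to rt; aq. HCl
Reagents that add atoms: triisopropyl borate, CC(C)OB(OC(C)C)OC(C)C; water, O
Why: Bromine–lithium exchange, trapping with a trialkyl borate and hydrolysis; exchange is much faster than ortho-lithiation, and the aryllithium 33, flanked by two CH positions, has no leaving group beside it.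

Step 18
Reactants: 28 6-iodo-2,3,4-trimethoxyphenol; 34 {3,5-dimethoxy-4-[3,4,5-trimethoxy-2-(3,4,5-trimethoxyphenoxy)phenoxy]phenyl}boronic acid
Product: 35 2-{3,5-dimethoxy-4-[3,4,5-trimethoxy-2-(3,4,5-trimethoxyphenoxy)phenoxy]phenoxy}-1-iodo-3,4,5-trimethoxybenzene (rings E–F–G–H iodide)
Conditions: Cu(OAc)2, pyridine, 4 Å MS, CH2Cl2, air, rt
Reagents that add atoms: none
Why: Second Chan–Lam coupling with the logic of step 15: the boronic acid carbon F1 has only CH neighbours, the crowded partner is the phenol, and the iodide of 28 survives for the next coupling.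

Step 19
Reactants: 35 rings E–F–G–H iodide (as named in step 18); 31 4-bromo-2,6-dimethoxyphenol
Product: 36 5-bromo-2-[2-{3,5-dimethoxy-4-[3,4,5-trimethoxy-2-(3,4,5-trimethoxyphenoxy)phenoxy]phenoxy}-3,4,5-trimethoxyphenoxy]-1,3-dimethoxybenzene (rings D–H pentamer bromide)
Conditions: CuI (cat.), picolinic acid, K3PO4, DMSO, 80 °C, argon
Reagents that add atoms: none
Why: Ullmann diaryl ether synthesis as in step 16: the hindered phenoxide of 31 couples at the iodide E1, and the bromide that will serve at D1 is retained.

Step 20
Reactants: 27 rings A–B–C phenol (as named in step 13); 36 rings D–H pentamer bromide (as named in step 19)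
Product: 37 henicosa-O-methyl ether of 38 (rings A–H; all 21 hydroxyls as methoxyls)
Conditions: CuI, picolinic acid, K3PO4, DMSO, 100 °C, argon
Reagents that add atoms: none
Why: Ullmann diaryl ether synthesis between a phenoxide with two ortho substituents (C2) and an aryl bromide whose reacting carbon D1 has only CH neighbours, the polarity this coupling handles best; no other halide or free hydroxyl is present.

Step 21
Reactants: 37 henicosa-O-methyl ether of 38
Product: 38 CNP0175816.0 (octamer with 21 free hydroxyls)
Conditions: BBr3 (large excess), CH2Cl2, −78 °C to rt; then MeOH and degassed H2O, argon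
Reagents that add atoms: none
Why: Lewis-acid cleavage of aryl methyl ethers: each methoxyl is complexed by boron and bromide attacks the methyl carbon. The diaryl ether bonds stay intact because bromide cannot attack an aryl carbon, and the degassed work-up protects the polyphenol from air.

## Compound list

1 | 2,3,4-trimethoxybenzaldehyde | COc1ccc(C=O)c(OC)c1OC | starting material
2 | 2,3,4-trimethoxyphenyl formate (not isolated) | O=COc1ccc(OC)c(OC)c1OC | intermediate
3 | 2,3,4-trimethoxyphenol | Oc1ccc(OC)c(OC)c1OC | intermediate
4 | 6-(hydroxymethyl)-2,3,4-trimethoxyphenol (not isolated) | OCc1cc(OC)c(OC)c(OC)c1O | intermediate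
5 | 2-hydroxy-3,4,5-trimethoxybenzaldehyde | O=Cc1cc(OC)c(OC)c(OC)c1O | intermediate
6 | 2-(benzyloxy)-3,4,5-trimethoxybenzaldehyde | O=Cc1cc(OC)c(OC)c(OC)c1OCc1ccccc1 | intermediate
7 | 2-(benzyloxy)-3,4,5-trimethoxyphenyl formate (not isolated) | O=COc1cc(OC)c(OC)c(OC)c1OCc1ccccc1 | intermediate
8 | 2-(benzyloxy)-3,4,5-trimethoxyphenol | Oc1cc(OC)c(OC)c(OC)c1OCc1ccccc1 | intermediate
9 | trichloroethylene | ClC=C(Cl)Cl | starting material
10 | dichloroacetylene (not isolated) | ClC#CCl | intermediate
11 | 2-(benzyloxy)-1-{[(E)-1,2-dichloroethenyl]oxy}-3,4,5-trimethoxybenzene | Cl/C=C(/Cl)Oc1cc(OC)c(OC)c(OC)c1OCc1ccccc1 | intermediate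
12 | 2-(benzyloxy)-1-[(chloroethynyl)oxy]-3,4,5-trimethoxybenzene (not isolated) | ClC#COc1cc(OC)c(OC)c(OC)c1OCc1ccccc1 | intermediate
13 | lithium [2-(benzyloxy)-3,4,5-trimethoxyphenoxy]acetylide (not isolated) | [Li]C#COc1cc(OC)c(OC)c(OC)c1OCc1ccccc1 | intermediate
14 | 2-(benzyloxy)-1-(ethynyloxy)-3,4,5-trimethoxybenzene | C#COc1cc(OC)c(OC)c(OC)c1OCc1ccccc1 | intermediate
15 | dimethyl squarate (3,4-dimethoxycyclobut-3-ene-1,2-dione) | COC1=C(OC)C(=O)C1=O | starting material
16 | rac-4-hydroxy-2,3-dimethoxycyclobut-2-en-1-one | COC1=C(OC)C(=O)C1O | intermediate
17 | rac-2,3-dimethoxy-4-oxocyclobut-2-en-1-yl acetate | COC1=C(OC)C(=O)C1OC(C)=O | intermediate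
18 | 2,3-dimethoxycyclobut-2-en-1-one | COC1=C(OC)C(=O)C1 | intermediate
19 | 2,3-dimethoxybuta-1,3-dien-1-one, methoxy(1-methoxyethenyl)ketene (not isolated) | C=C(OC)C(OC)=C=O | intermediate
20 | rac-3-[2-(benzyloxy)-3,4,5-trimethoxyphenoxy]-4-methoxy-4-(1-methoxyethenyl)cyclobut-2-en-1-one (not isolated) | C=C(OC)C1(OC)C(=O)C=C1Oc1cc(OC)c(OC)c(OC)c1OCc1ccccc1 | intermediate
21 | (3Z)-3-[2-(benzyloxy)-3,4,5-trimethoxyphenoxy]-4,5-dimethoxyhexa-1,3,5-trien-1-one (not isolated) | O=C=C/C(Oc1cc(OC)c(OC)c(OC)c1OCc1ccccc1)=C(/OC)C(OC)=C | intermediate
22 | 3-[2-(benzyloxy)-3,4,5-trimethoxyphenoxy]-4,5-dimethoxycyclohexa-2,4-dien-1-one (not isolated) | O=C1C=C(Oc2cc(OC)c(OC)c(OC)c2OCc2ccccc2)C(OC)=C(OC)C1 | intermediate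
23 | 5-[2-(benzyloxy)-3,4,5-trimethoxyphenoxy]-3,4-dimethoxyphenol | Oc1cc(OC)c(OC)c(Oc2cc(OC)c(OC)c(OC)c2OCc2ccccc2)c1 | intermediate
24 | 5-[2-(benzyloxy)-3,4,5-trimethoxyphenoxy]-3,4-dimethoxyphenyl trifluoromethanesulfonate | O=S(=O)(Oc1cc(OC)c(OC)c(Oc2cc(OC)c(OC)c(OC)c2OCc2ccccc2)c1)C(F)(F)F | intermediate
25 | 2,4,6-trimethoxyphenol | COc1cc(OC)c(O)c(OC)c1 | starting material
26 | 2-{5-[2-(benzyloxy)-3,4,5-trimethoxyphenoxy]-3,4-dimethoxyphenoxy}-1,3,5-trimethoxybenzene | COc1cc(OC)c(Oc2cc(OC)c(OC)c(Oc3cc(OC)c(OC)c(OC)c3OCc3ccccc3)c2)c(OC)c1 | intermediate
27 | 6-[2,3-dimethoxy-5-(2,4,6-trimethoxyphenoxy)phenoxy]-2,3,4-trimethoxyphenol | COc1cc(OC)c(Oc2cc(OC)c(OC)c(Oc3cc(OC)c(OC)c(OC)c3O)c2)c(OC)c1 | intermediate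
28 | 6-iodo-2,3,4-trimethoxyphenol | Oc1c(I)cc(OC)c(OC)c1OC | intermediate
29 | (3,4,5-trimethoxyphenyl)boronic acid | COc1cc(B(O)O)cc(OC)c1OC | starting material
30 | 1-iodo-3,4,5-trimethoxy-2-(3,4,5-trimethoxyphenoxy)benzene | COc1cc(Oc2c(I)cc(OC)c(OC)c2OC)cc(OC)c1OC | intermediate
31 | 4-bromo-2,6-dimethoxyphenol | COc1cc(Br)cc(OC)c1O | starting material
32 | 5-bromo-1,3-dimethoxy-2-[3,4,5-trimethoxy-2-(3,4,5-trimethoxyphenoxy)phenoxy]benzene | COc1cc(Br)cc(OC)c1Oc1cc(OC)c(OC)c(OC)c1Oc1cc(OC)c(OC)c(OC)c1 | intermediate
33 | {3,5-dimethoxy-4-[3,4,5-trimethoxy-2-(3,4,5-trimethoxyphenoxy)phenoxy]phenyl}lithium (not isolated) | [Li]c1cc(OC)c(Oc2cc(OC)c(OC)c(OC)c2Oc2cc(OC)c(OC)c(OC)c2)c(OC)c1 | intermediate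
34 | {3,5-dimethoxy-4-[3,4,5-trimethoxy-2-(3,4,5-trimethoxyphenoxy)phenoxy]phenyl}boronic acid | COc1cc(B(O)O)cc(OC)c1Oc1cc(OC)c(OC)c(OC)c1Oc1cc(OC)c(OC)c(OC)c1 | intermediate
35 | 2-{3,5-dimethoxy-4-[3,4,5-trimethoxy-2-(3,4,5-trimethoxyphenoxy)phenoxy]phenoxy}-1-iodo-3,4,5-trimethoxybenzene | COc1cc(Oc2c(I)cc(OC)c(OC)c2OC)cc(OC)c1Oc1cc(OC)c(OC)c(OC)c1Oc1cc(OC)c(OC)c(OC)c1 | intermediate
36 | 5-bromo-2-[2-{3,5-dimethoxy-4-[3,4,5-trimethoxy-2-(3,4,5-trimethoxyphenoxy)phenoxy]phenoxy}-3,4,5-trimethoxyphenoxy]-1,3-dimethoxybenzene | COc1cc(Br)cc(OC)c1Oc1cc(OC)c(OC)c(OC)c1Oc1cc(OC)c(Oc2cc(OC)c(OC)c(OC)c2Oc2cc(OC)c(OC)c(OC)c2)c(OC)c1 | intermediate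
37 | henicosa-O-methyl ether of 38 (every hydroxyl of 38 as a methoxyl) | COc1cc(OC)c(Oc2cc(OC)c(OC)c(Oc3cc(OC)c(OC)c(OC)c3Oc3cc(OC)c(Oc4cc(OC)c(OC)c(OC)c4Oc4cc(OC)c(Oc5cc(OC)c(OC)c(OC)c5Oc5cc(OC)c(OC)c(OC)c5)c(OC)c4)c(OC)c3)c2)c(OC)c1 | intermediate
38 | CNP0175816.0, linear octamer of rings A–H with 21 hydroxyls and ether bonds A2–O–B1, B5–O–C1, C2–O–D1, D4–O–E1, E2–O–F1, F4–O–G1, G2–O–H1 | Oc1cc(O)c(Oc2cc(O)c(O)c(Oc3cc(O)c(O)c(O)c3Oc3cc(O)c(Oc4cc(O)c(O)c(O)c4Oc4cc(O)c(Oc5cc(O)c(O)c(O)c5Oc5cc(O)c(O)c(O)c5)c(O)c4)c(O)c3)c2)c(O)c1 | target

## Step count and least certain steps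

Total step count: 21. Longest linear sequence: 12 steps (steps 1–6, 10–13, 20, 21).

**Step 10 (key step).** The most likely failure is a (2+2) addition that is too slow. The aryloxy oxygen shares its lone pair with ring C, so 14 is a weaker nucleophile than an alkyl ynol ether; the vinylketene 19 may then be lost by dimerisation while 14 polymerises at the temperature required. Acylation of the product phenol by 19 is a second drain, which the carbonate treatment is meant to reverse. The fallback uses known reactions only and sets out from the phenol 8. It is coupled with commercial 3-bromo-4,5-dimethoxybenzaldehyde under CuI, picolinic acid and K3PO4 in DMSO (Ullmann ether synthesis; one ortho substituent on each partner, bromide activated by the formyl group). This gives 3-[2-(benzyloxy)-3,4,5-trimethoxyphenoxy]-4,5-dimethoxybenzaldehyde F1. Baeyer–Villiger oxidation with mCPBA then gives 3-[2-(benzyloxy)-3,4,5-trimethoxyphenoxy]-4,5-dimethoxyphenyl formate F2, and methanolysis with K2CO3 returns to the route at 23. Ring B is then bought instead of built, and B5–O–C1 is made by arylation.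

**Step 9.** The risk is protonation of the enolate at C2 instead of C4, which would move the double bond to C3–C4 and lead to the wrong oxygen pattern in ring B; over-reduction or ring cleavage of the strained enone is a second risk. The fallback sets out from the alcohol 16. Acylation with phenyl chlorothionoformate and pyridine gives rac-O-(2,3-dimethoxy-4-oxocyclobut-2-en-1-yl) O-phenyl carbonothioate F3. Reduction with Bu3SnH and Et3B/air at room temperature (Barton–McCombie deoxygenation) should deliver hydrogen to the less hindered terminus C4 of the allyl-type radical and rejoin the route at 18.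

**Step 12.** The risk is slow C–O reductive elimination from an electron-rich arylpalladium phenoxide, so that cleavage of the triflate S–O bond by phenoxide (regenerating 23) and oxidation of the electron-rich phenol 25 take over. The fallback sets out from 24. Miyaura borylation (B2pin2, Pd(dppf)Cl2, KOAc, dioxane, 80 °C) gives 2-{5-[2-(benzyloxy)-3,4,5-trimethoxyphenoxy]-3,4-dimethoxyphenyl}-4,4,5,5-tetramethyl-1,3,2-dioxaborolane F4. Chan–Lam coupling of F4 with 25 (Cu(OAc)2, pyridine, air, rt) returns at 26.

**Step 16.** The risk is loss of chemoselectivity between iodide and bromide. Once 32 has formed, its bromide can be attacked by remaining phenoxide of 31, giving higher oligomers; the three ortho substituents around the new bond also slow the wanted coupling, so protodeiodination gains ground. The fallback sets out from 30. Iodine–lithium exchange (n-BuLi, THF, −78 °C), B(OiPr)3 and hydrolysis give [3,4,5-trimethoxy-2-(3,4,5-trimethoxyphenoxy)phenyl]boronic acid F5. Chan–Lam coupling of F5 with 31 (Cu(OAc)2, pyridine, air, rt), in which no carbon–halogen bond is activated, returns at 32. Step 19 is the same reaction on a larger iodide and would be judged by the outcome here.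

**Step 20.** The risk is a slow union of two large electron-rich partners at a phenoxide with two ortho substituents, so that protodebromination of 36 and oxidative degradation of 27 at 100 °C compete. The fallback sets out from 36. Bromine–lithium exchange, B(OiPr)3 and hydrolysis give the rings D–H pentamer boronic acid F6 (36 with B(OH)2 in place of bromine). Chan–Lam coupling of F6 with 27 at room temperature returns at 37.

**Step 21.** The risks are incomplete cleavage at some of the 21 methoxyls, and oxidation or irreversible adsorption of the free polyphenol during isolation, at a stage where partially methylated material cannot be removed. The fallback sets out from 37. The crude product of the BBr3 cleavage is not isolated as the polyphenol but acetylated at once (Ac2O, pyridine) to the henicosaacetate F7 of 38, which is stable in air and can be chromatographed and checked for residual methoxyls. Zemplén deacetylation (catalytic NaOMe in degassed MeOH, then acidic resin) returns at 38.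

## Further compounds

F1 | step 10 | 3-[2-(benzyloxy)-3,4,5-trimethoxyphenoxy]-4,5-dimethoxybenzaldehyde | O=Cc1cc(OC)c(OC)c(Oc2cc(OC)c(OC)c(OC)c2OCc2ccccc2)c1
F2 | step 10 | 3-[2-(benzyloxy)-3,4,5-trimethoxyphenoxy]-4,5-dimethoxyphenyl formate | O=COc1cc(OC)c(OC)c(Oc2cc(OC)c(OC)c(OC)c2OCc2ccccc2)c1
F3 | step 9 | rac-O-(2,3-dimethoxy-4-oxocyclobut-2-en-1-yl) O-phenyl carbonothioate | COC1=C(OC)C(=O)C1OC(=S)Oc1ccccc1
F4 | step 12 | 2-{5-[2-(benzyloxy)-3,4,5-trimethoxyphenoxy]-3,4-dimethoxyphenyl}-4,4,5,5-tetramethyl-1,3,2-dioxaborolane | COc1cc(B2OC(C)(C)C(C)(C)O2)cc(Oc2cc(OC)c(OC)c(OC)c2OCc2ccccc2)c1OC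
F5 | step 16 | [3,4,5-trimethoxy-2-(3,4,5-trimethoxyphenoxy)phenyl]boronic acid | COc1cc(Oc2c(B(O)O)cc(OC)c(OC)c2OC)cc(OC)c1OC
F6 | step 20 | rings D–H pentamer boronic acid, [4-(2-{3,5-dimethoxy-4-[3,4,5-trimethoxy-2-(3,4,5-trimethoxyphenoxy)phenoxy]phenoxy}-3,4,5-trimethoxyphenoxy)-3,5-dimethoxyphenyl]boronic acid | COc1cc(B(O)O)cc(OC)c1Oc1cc(OC)c(OC)c(OC)c1Oc1cc(OC)c(Oc2cc(OC)c(OC)c(OC)c2Oc2cc(OC)c(OC)c(OC)c2)c(OC)c1
F7 | step 21 | henicosaacetate of 38 (every hydroxyl of 38 as an acetate) | CC(=O)Oc1cc(OC(C)=O)c(Oc2cc(OC(C)=O)c(OC(C)=O)c(Oc3cc(OC(C)=O)c(OC(C)=O)c(OC(C)=O)c3Oc3cc(OC(C)=O)c(Oc4cc(OC(C)=O)c(OC(C)=O)c(OC(C)=O)c4Oc4cc(OC(C)=O)c(Oc5cc(OC(C)=O)c(OC(C)=O)c(OC(C)=O)c5Oc5cc(OC(C)=O)c(OC(C)=O)c(OC(C)=O)c5)c(OC(C)=O)c4)c(OC(C)=O)c3)c2)c(OC(C)=O)c1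
A1 | alternative 1 | CpRu hexafluorophosphate complex of the deca-O-methyl rings A–B–C–D tetramer with benzyl ether at D4, drawn as separated components | COc1cc(OC)c(Oc2cc(OC)c(OC)c(Oc3cc(OC)c(OC)c(OC)c3Oc3cc(OC)c(OCc4ccccc4)c(OC)c3)c2)c(OC)c1.[cH-]1cccc1.[Ru+2].F[P-](F)(F)(F)(F)F
A2 | alternative 1 | [CpRu(η6-1,2-dichloro-3,4,5-trimethoxybenzene)]PF6, drawn as separated components | COc1cc(Cl)c(Cl)c(OC)c1OC.[cH-]1cccc1.[Ru+2].F[P-](F)(F)(F)(F)F
A3 | alternative 2 | 2-(3-bromo-4,5-dimethoxyphenoxy)benzene-1,3,5-triol | Oc1cc(O)c(Oc2cc(Br)c(OC)c(OC)c2)c(O)c1
A4 | alternative 2 | methyl 6-(3-bromo-4,5-dimethoxyphenoxy)-3,5-dioxohexanoate | COC(=O)CC(=O)CC(=O)COc1cc(Br)c(OC)c(OC)c1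
A5 | alternative 3 | 3,4,5-trimethoxy-2-(3,4,5-trimethoxyphenoxy)phenol | Oc1cc(OC)c(OC)c(OC)c1Oc1cc(OC)c(OC)c(OC)c1
A6 | alternative 3 | rac-3,4-dimethoxy-4-(1-methoxyethenyl)-2-(3,4,5-trimethoxyphenoxy)cyclobut-2-en-1-one | C=C(OC)C1(OC)C(OC)=C(Oc2cc(OC)c(OC)c(OC)c2)C1=O
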